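**Assumption:** atoms are labelled with ent-kaurane numbering (C1–C20), and 1, 7 and 10 are bought enantiopure (10 is a prostaglandin-type building block sold in both enantiomeric forms).

## Retrosynthetic overview
- The C16=C17 methylene is added last. The 10-membered ring is closed at C7–C8 by a Nozaki–Hiyama–Kishi reaction between the C7 aldehyde and a 2-iodocyclopentenone.
- The C9–C10 bond and its quaternary centre come from a photochemical step. An alkoxy radical at C7–O abstracts H from C10, and the resulting C10 radical is acylated on nickel by an "east" thioester.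
- The east half is made by a photoredox decarboxylative Giese addition (C12–C13). The radical comes from L-malic acid and the acceptor is (S)-4-silyloxycyclopentenone, which carries a masked enone.
- Ring A comes from (R)-citronellal by cation–olefin cyclisation of its enol acetate.
- Ring order: A (step 2), D (bought, unmasked in step 10), macrocycle (step 13).

## Route

**Step 1**
Reactants: 1 (R)-(+)-citronellal
Product: 2 (1E,3R)-3,7-dimethylocta-1,6-dien-1-yl acetate (E/Z mixture, E drawn)
Conditions: Ac2O, KOAc (cat.), 130 °C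
Reagents that add atoms: acetic anhydride CC(=O)OC(C)=O
Why: Enol acetate formation leaves the bought methyl stereocentre untouched and turns the α-carbon (future C5) into a π-nucleophile.

**Step 2**
Reactants: 2 enol acetate
Product: 3 (1S,6R)-2,2,6-trimethylcyclohexane-1-carbaldehyde (trans)
Conditions: 85 % H3PO4, toluene, 90 °C; H2O
Reagents that add atoms: none
Why: In this Brønsted-acid cation–olefin cyclisation the tertiary cation is captured by the enol acetate through a chair with the methyl equatorial, and the epimerisable formyl carbon settles diequatorial, so C5 is set trans to the bought methyl centre.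

**Step 3**
Reactants: 3 trans aldehyde
Product: 4 (2S,3R)-2-ethenyl-1,1,3-trimethylcyclohexane
Conditions: Ph3PCH3Br, KOtBu, THF, 0 °C to rt
Reagents that add atoms: methyltriphenylphosphonium bromide C[P+](c1ccccc1)(c1ccccc1)c1ccccc1.[Br-]
Why: Wittig methylenation adds C7, and the α-centre is already in its thermodynamic trans arrangement, so it cannot be lost.

**Step 4**
Reactants: 4 vinylcyclohexane
Product: 5 2-[(1S,6R)-2,2,6-trimethylcyclohexyl]ethan-1-ol
Conditions: 9-BBN, THF; H2O2, NaOH
Reagents that add atoms: hydrogen peroxide OO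
Why: Anti-Markovnikov hydroboration–oxidation of the only alkene places the oxygen on C7.

**Step 5**
Reactants: 5 primary alcohol
Product: 6 2-{2-[(1S,6R)-2,2,6-trimethylcyclohexyl]ethoxy}isoindoline-1,3-dione
Conditions: N-hydroxyphthalimide, PPh3, DIAD, THF, 0 °C to rt
Reagents that add atoms: N-hydroxyphthalimide ON1C(=O)c2ccccc2C1=O
Why: A Mitsunobu reaction on an unhindered primary alcohol gives the reducible N–O precursor of the C7 alkoxy radical.

**Step 6**
Reactants: 7 L-(S)-malic acid
Product: 8 (S)-2-acetoxysuccinic anhydride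
Conditions: AcCl, 45 °C
Reagents that add atoms: acetyl chloride CC(=O)Cl
Why: O-Acetylation and cyclodehydration install the final C11 acetate without touching the bought C11 stereocentre.

**Step 7**
Reactants: 8 acetoxysuccinic anhydride
Product: 9 (3S)-3-acetoxy-4-oxo-4-(pyridin-2-ylsulfanyl)butanoic acid
Conditions: pyridine-2-thiol, CH2Cl2, 0 °C to rt
Reagents that add atoms: pyridine-2-thiol Sc1ccccn1
Why: Regioselective anhydride opening occurs at the more electrophilic carbonyl next to the acetoxy group, as it does with alcohols and amines, so C9 becomes the thioester and the distal carboxyl stays free.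

**Step 8**
Reactants: 9 thioester acid; 10 (4S)-4-[(tert-butyldimethylsilyl)oxy]cyclopent-2-en-1-one
Product: 12 S-pyridin-2-yl (2S)-2-acetoxy-3-[(1S,2S)-2-{[tert-butyl(dimethyl)silyl]oxy}-4-oxocyclopentyl]propanethioate, via 1,3-dioxoisoindolin-2-yl (3S)-3-acetoxy-4-oxo-4-(pyridin-2-ylsulfanyl)butanoate 11 (not isolated)
Conditions: N-hydroxyphthalimide, DIC, CH2Cl2, 0 °C; then 10, Hantzsch ester, Ru(bpy)3(PF6)2 (1 mol %), blue LED, rt
Reagents that add atoms: none
Why: In this photoredox decarboxylative Giese addition the primary C12 radical adds to the enone β-carbon anti to the silyloxy group, so C13 is set by the bought carbinol centre, and the D-ring enone stays masked as a β-silyloxy ketone.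

**Step 9**
Reactants: 6 N-alkoxyphthalimide; 12 thioester
Product: 13 (2S)-1-[(1R,2R)-2-(2-hydroxyethyl)-1,3,3-trimethylcyclohexyl]-1-oxo-3-[(1S,2S)-2-{[tert-butyl(dimethyl)silyl]oxy}-4-oxocyclopentyl]propan-2-yl acetate
Conditions: NiBr2·dme (10 mol %), dtbbpy (12 mol %), fac-Ir(ppy)3 (1 mol %), Hantzsch ester (1.5 equiv), DMA, 450 nm LED, rt
Reagents that add atoms: none
Why: Proposed new method: radical-relay cross-electrophile acylation, in which excited Ir(ppy)3 (turned over by the Hantzsch ester) cleaves the N–O bond of 6, the primary alkoxy radical abstracts the only δ-hydrogen (axial C10–H, six-membered 1,5-HAT), and the tertiary C10 radical is captured by the acyl–Ni(II) species formed from Ni(0) and the C(O)–S bond of 12, after which Ni(III) reductively eliminates the C9–C10 bond; capture occurs on the face opposite the syn-axial C4 methyl and the C5 side chain, so the acyl group ends trans to C6 and the methyl axial (10R); the closest known reaction types are Ni-catalysed ketone synthesis from tertiary N-hydroxyphthalimide esters with 2-pyridyl thioesters and photoredox δ-C–H alkylation of N-alkoxyphthalimides, which have not been merged or used to build a quaternary stereocentre.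

**Step 10**
Reactants: 13 keto alcohol
Product: 14 (2S)-1-[(1R,2R)-2-(2-hydroxyethyl)-1,3,3-trimethylcyclohexyl]-1-oxo-3-[(1S)-4-oxocyclopent-2-en-1-yl]propan-2-yl acetate
Conditions: DBU, CH2Cl2, 0 °C, short contact
Reagents that add atoms: none
Why: E1cB loss of the β-silyloxy group through the unhindered C8 enolate unmasks the C8=C14 enone, while the C11–H next to the neopentyl ketone is kinetically shielded.

**Step 11**
Reactants: 14 enone alcohol
Product: 15 (2S)-1-[(1R,2R)-2-(2-hydroxyethyl)-1,3,3-trimethylcyclohexyl]-3-[(1S)-3-iodo-4-oxocyclopent-2-en-1-yl]-1-oxopropan-2-yl acetate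
Conditions: I2, pyridine/CH2Cl2, 0 °C to rt
Reagents that add atoms: iodine II
Why: Johnson α-iodination (pyridine conjugate addition, iodination, elimination) touches only the enone α-carbon C8.

**Step 12**
Reactants: 15 iodoenone alcohol
Product: 16 (2S)-3-[(1S)-3-iodo-4-oxocyclopent-2-en-1-yl]-1-oxo-1-[(1R,2R)-1,3,3-trimethyl-2-(2-oxoethyl)cyclohexyl]propan-2-yl acetate
Conditions: Dess–Martin periodinane, CH2Cl2, 0 °C to rt; used directly
Reagents that add atoms: none
Why: Dess–Martin oxidation is non-basic, so the C7 aldehyde forms without triggering the six-ring aldol with C11.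

**Step 13**
Reactants: 16 iodoenone aldehyde
Product: 17 16-demethylene derivative of the target (5R,7R,10R,11S,13S; bicyclo[7.2.1] macrocycle with C16H2)
Conditions: CrCl2 (8 equiv), NiCl2 (2 mol %), DMSO/THF, 2 mM, rt; H2O
Reagents that add atoms: none
Why: Nozaki–Hiyama–Kishi macrocyclisation is selective for the aldehyde over both ketones, and in the B-ring-like chair folding imposed by the diequatorial C5 and C10 arms the O–Cr group sits pseudo-equatorial on the ring periphery, which gives 7R.

**Step 14**
Reactants: 17 macrocyclic enone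
Product: 18 target CNP0165527.2 (5R,7R,10R,11S,13R)
Conditions: (CH2O)n, N-methylanilinium trifluoroacetate, THF, reflux
Reagents that add atoms: formaldehyde (as paraformaldehyde) C=O
Why: Mannich-type α-methylenation under weakly acidic conditions can reach only C16, which is the sole CH2 next to a carbonyl, and creates no stereocentre.

## Compound list
1 | (R)-(+)-citronellal | C[C@H](CCC=C(C)C)CC=O | starting material
2 | (1E,3R)-3,7-dimethylocta-1,6-dien-1-yl acetate | C[C@H](CCC=C(C)C)/C=C/OC(C)=O | intermediate
3 | (1S,6R)-2,2,6-trimethylcyclohexane-1-carbaldehyde | C[C@@H]1CCCC(C)(C)[C@H]1C=O | intermediate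
4 | (2S,3R)-2-ethenyl-1,1,3-trimethylcyclohexane | C[C@@H]1CCCC(C)(C)[C@H]1C=C | intermediate
5 | 2-[(1S,6R)-2,2,6-trimethylcyclohexyl]ethan-1-ol | C[C@@H]1CCCC(C)(C)[C@H]1CCO | intermediate
6 | 2-{2-[(1S,6R)-2,2,6-trimethylcyclohexyl]ethoxy}isoindoline-1,3-dione | C[C@@H]1CCCC(C)(C)[C@H]1CCON1C(=O)c2ccccc2C1=O | intermediate
7 | L-(S)-malic acid | OC(=O)C[C@H](O)C(=O)O | starting material
8 | (S)-2-acetoxysuccinic anhydride | CC(=O)O[C@H]1CC(=O)OC1=O | intermediate
9 | (3S)-3-acetoxy-4-oxo-4-(pyridin-2-ylsulfanyl)butanoic acid | OC(=O)C[C@H](OC(C)=O)C(=O)Sc1ccccn1 | intermediate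
10 | (4S)-4-[(tert-butyldimethylsilyl)oxy]cyclopent-2-en-1-one | O=C1C=C[C@@H](O[Si](C)(C)C(C)(C)C)C1 | starting material
11 | 1,3-dioxoisoindolin-2-yl (3S)-3-acetoxy-4-oxo-4-(pyridin-2-ylsulfanyl)butanoate | O=C(C[C@H](OC(C)=O)C(=O)Sc1ccccn1)ON1C(=O)c2ccccc2C1=O | intermediate
12 | S-pyridin-2-yl (2S)-2-acetoxy-3-[(1S,2S)-2-(TBSO)-4-oxocyclopentyl]propanethioate | O=C1C[C@H](C[C@H](OC(C)=O)C(=O)Sc2ccccn2)[C@@H](O[Si](C)(C)C(C)(C)C)C1 | intermediate
13 | C9–C10 coupled keto alcohol (β-silyloxy ketone) | O=C1C[C@H](C[C@H](OC(C)=O)C(=O)[C@]2(C)CCCC(C)(C)[C@H]2CCO)[C@@H](O[Si](C)(C)C(C)(C)C)C1 | intermediate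
14 | enone alcohol | O=C1C=C[C@@H](C[C@H](OC(C)=O)C(=O)[C@]2(C)CCCC(C)(C)[C@H]2CCO)C1 | intermediate
15 | 2-iodoenone alcohol | O=C1C(I)=C[C@@H](C[C@H](OC(C)=O)C(=O)[C@]2(C)CCCC(C)(C)[C@H]2CCO)C1 | intermediate
16 | 2-iodoenone aldehyde | O=C1C(I)=C[C@@H](C[C@H](OC(C)=O)C(=O)[C@]2(C)CCCC(C)(C)[C@H]2CC=O)C1 | intermediate
17 | 16-demethylene derivative of the target | C1C(=O)C2=C[C@H]1C[C@H](OC(C)=O)C(=O)[C@]1(C)CCCC(C)(C)[C@H]1C[C@H]2O | intermediate
18 | CNP0165527.2 | C=C1C(=O)C2=C[C@H]1C[C@H](OC(C)=O)C(=O)[C@]1(C)CCCC(C)(C)[C@H]1C[C@H]2O | target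

## Step count and risks
Total steps: 14. Longest linear sequence: 11 (steps 1–5 and 9–14).

**Step 9 (proposed new step).**
- Risks: the Hantzsch ester may quench the tertiary radical by H-atom transfer, nickel capture of so hindered a radical may be slow, and the α-acetoxy acyl–nickel species may decarbonylate.
- The fallback uses known chemistry, sets out from 5 and comes back at 13.
- Hypoiodite photolysis (PhI(OAc)2, I2, hν, cyclohexane) converts 5 into the cis-fused ether 4,4,7a-trimethyloctahydro-1-benzofuran F1.
- TMSBr (CH2Cl2, −20 °C) then opens the tertiary C–O bond to give the tertiary bromide [2-(2-bromo-2,6,6-trimethylcyclohexyl)ethoxy]trimethylsilane F2. The configuration at C–Br is of no consequence.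
- An established Ni/Zn reductive acylation of tertiary alkyl bromides (NiBr2·dme, dtbbpy, Zn, MgCl2, DMA) couples F2 with 12. A citric acid work-up removes the silyl group and gives 13.

**Step 13.**
- Risks: strain in the 10-membered ring, Cr(II) attack on the α-acetoxy ketone, and the wrong C7 epimer.
- The fallback sets out from 14 and comes back at 17.
- Dess–Martin oxidation of 14 gives the iodine-free enone aldehyde (2S)-1-oxo-3-[(1S)-4-oxocyclopent-2-en-1-yl]-1-[(1R,2R)-1,3,3-trimethyl-2-(2-oxoethyl)cyclohexyl]propan-2-yl acetate F3.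
- F3 is closed by an intramolecular phosphine-catalysed Morita–Baylis–Hillman reaction (PMe3, t-BuOH/THF, high dilution) to give 17. This closure is reversible, so the C7 centre can equilibrate.

**Step 14.**
- Risks: sluggish enolisation towards C16, and acid- or heat-induced damage to the cross-conjugated product.
- The fallback sets out from 17 and comes back at 18.
- Eschenmoser's salt (CH2Cl2/MeCN, 40 °C, no base) gives the isolable Mannich base F4.
- MeI converts F4 into the ammonium iodide F5.
- Aqueous NaHCO3/CH2Cl2 at 0 °C eliminates F5 to give 18.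

## Further compounds
F1 | step 9 | cis-4,4,7a-trimethyloctahydro-1-benzofuran | C[C@]12CCCC(C)(C)[C@H]1CCO2
F2 | step 9 | [2-(2-bromo-2,6,6-trimethylcyclohexyl)ethoxy]trimethylsilane | Br[C@]1(C)CCCC(C)(C)[C@H]1CCO[Si](C)(C)C
F3 | step 13 | enone aldehyde without iodine | O=C1C=C[C@@H](C[C@H](OC(C)=O)C(=O)[C@]2(C)CCCC(C)(C)[C@H]2CC=O)C1
F4 | step 14 | 16-[(dimethylamino)methyl]-16-demethylene derivative of the target | CN(C)C[C@@H]1C(=O)C2=C[C@H]1C[C@H](OC(C)=O)C(=O)[C@]1(C)CCCC(C)(C)[C@H]1C[C@H]2O
F5 | step 14 | 16-[(trimethylammonio)methyl]-16-demethylene derivative of the target (iodide) | C[N+](C)(C)C[C@@H]1C(=O)C2=C[C@H]1C[C@H](OC(C)=O)C(=O)[C@]1(C)CCCC(C)(C)[C@H]1C[C@H]2O.[I-]
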